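## Structural features

Broussoflavonol E is a flavonol: a 4H-chromen-4-one (rings A and C) with hydroxyls at C3, C5 and C7, joined through the C2–C1' bond to ring B. Ring A carries a 1,1-dimethylallyl (2-methylbut-3-en-2-yl) group at C8, a quaternary carbon wedged between O1 (on C8a) and the C7 hydroxyl. Ring B is a benzene with five contiguous substituents: the link to C2 at C1', a prenyl group at C2', a 2,2-dimethyldihydropyran (chroman ring) fused across C3' (CH2) and C4' (O), and a free hydroxyl at C5'. The molecule has no stereocentre, so no stereochemical relationship has to be set or kept. The fragile parts are the two electron-rich alkenes (acid adds to them, and the C8 side chain can cyclise onto the 7-OH), the tertiary alkyl aryl ether of the chroman (lost with hard Lewis acids) and the 3-hydroxy-4-pyranone polyphenol (oxidised in base and air); hydrogenation and hard ether cleavage are therefore excluded late in the route. The real difficulties are the crowded ring B with its hindered bond to C2, the placing of the quaternary carbon at C8 and not at C6, and telling four hydroxyls apart. The central step uses the fact that O1 (on C8a) and the carbonyl carbon C4 (on C4a) are ortho neighbours on ring A, with the C5 oxygen next to C4a. This is the oxygen/acyl 1,2-pattern that a 3-alkoxybenzyne produces when it inserts into the C–O bond of a carboxylic acid, and with an arylpropiolic acid the resulting ynone only needs the O1–C2 bond to complete ring C.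

## Logic of the disconnections

28 to 27: the C8–C(quaternary) bond is cut and the side chain is returned, with allyl transposition, to an ether on O7. A tertiary carbon on an arene position flanked by two oxygens is hard to reach by substitution, whereas a [3,3] shift delivers it from a primary allyl ether. This removes the only quaternary sp3 carbon of ring A from all earlier stages. The forward step must go to C8 and not C6, and it is placed last so that the ortho-(1,1-dimethylallyl)phenol never meets acid.

27 to 26 to 25 to 22: the O7–CH2 bond, then the three acetal C–O bonds, then the C3–O bond are cut. The ether is cut because O7 is the most acidic hydroxyl of 26. The acetals are cut together because one mild acid step can free rings A and B. C3–O is cut because C3–H is the one acidic vinylic hydrogen of 22. The forward demands are site selectivity among four hydroxyls, acid mild enough for the prenyl alkene, and metalation at C3 only.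

22 to 19 plus 9: the O1–C8a, C4a–C4 and O1–C2 bonds are cut. This divides the molecule into a ring A piece and a ring B piece of similar size and removes ring C. The forward step must add the carboxylate oxygen to the aryne carbon remote from the flanking oxygen, transfer the acyl group before the aryl anion is protonated, and close the ring in the 6-endo mode.

9 to 7 to 3 to 2 to 1: the O–S bond, the carbamate, the C–Si bond and two acetal C–O bonds are cut, back to a symmetric triphenol. The symmetry of 2 removes the left/right question but not every ambiguity. In 3 two kinds of ring position are open to metalation: the one between the carbamate and an acetal oxygen, and the one between the two acetal oxygens. The forward step must therefore be steered by the stronger directing group. A wrongly silylated isomer would have silicon para to the sulfonate and could not release an aryne, so it could not lead to an isomeric flavone.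

19 to 17 to 16: the C–CO2H bond and the alkyne are cut back to the aldehyde carbon. An aldehyde is the natural handle on ring B, and dibromo-olefination followed by elimination and carboxylation adds the two carbons in two operations. The forward steps must avoid acid strong enough to remove the acetal.

16 to 15 to 14 to 13: the acetal on the ring B oxygen is traced back to a methyl ether, and the aryl–CH2 bond of the prenyl group is cut to an aryl bromide. The methyl ether is kept through the early steps because only then is there a single free phenol. It is exchanged before the union because it could not be removed from the final product. The exchange must come after the bromide has been used, since a thiolate would displace a bromide ortho to the formyl group. The coupling must give the linear prenyl isomer at a doubly ortho-substituted carbon.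

13 to 11 to 10: the chroman O–C(quaternary) and aryl–CH2 bonds are cut. The ring comes from a tertiary allyl ether by a [3,3] shift to the only free ortho carbon, followed by acid-mediated closure. The bromine and the aldehyde are already correctly placed in 10. The forward demand is O-allylation at the tertiary terminus.

## Other disconnections considered

Alternative 1: The cut runs through ring A itself. C8–C8a and C6–C7 are the new bonds and C4a–C8a is opened and closed again, so ring A is built from 3-ethoxycyclobut-2-en-1-one A2 and the siloxyalkyne A3, which already carries the 1,1-dimethylallyl group. In the forward step, heating would open A2 to a vinylketene, which adds A3 in a [2+2] sense; the new cyclobutenone opens, the dienylketene closes by 6π electrocyclisation and tautomerises to the phenol A1.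
- In its favour: the quaternary side chain sits on the future C8 by construction. The three ring A oxygens come out differentiated (free hydroxyl for O1, silyl ether at O7, ethyl ether at O5), and the future C4a is left as C–H. On these two points, the C8/C6 choice and the selective alkylation of O7, it is better than the chosen plan.
- Against it here: A3 needs several steps of ynolate chemistry, and its reacting alkyne carbon is neopentyl-like. A1 would still have to be acylated at C4a and taken through a separate ring C synthesis and C3 oxygenation. The O5 ethyl ether would have to be cleaved at the end by a Lewis acid beside two alkenes and the tertiary chroman ether.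
- Comparison: structurally it solves ring A only, whereas the aryne insertion joins ring A to ring B and closes ring C in one operation. Mechanistically both are well-understood cascades, pericyclic in one case and polar in the other, and are equal in that respect. In step economy the chosen plan is ahead: 9 is four steps from 1, while A1 needs its own precursors plus extra steps for ring C and for the ethyl ether.

Alternative 2: The cut is in the chroman of ring B, at its C4–C3 and O1–C2 bonds (chroman numbering). In the forward step, hydroxymethylation of 10 ortho to the phenol would give the benzylic alcohol A5. Heating would expel water to an ortho-quinone methide, which takes up isobutene A6 in an inverse-demand [4+2] cycloaddition to give A4. A4 is the same compound as 13, so everything downstream would be unchanged.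
- In its favour: two steps from 10, no transition metal, no special allyl carbonate, and an unambiguous orientation of A6 (the substituted carbon goes to oxygen).
- Against it here: the quinone methide forms only at high temperature, where it can also oligomerise or alkylate its own precursor. A6 is a gas of modest nucleophilicity, so a pressure vessel and a large excess would be needed.
- Comparison: the step count is equal (two steps against steps 5 and 6) and the product is identical. The alternative is better in reagent cost and has no branched/linear question. The chosen sequence is better in that both bond formations after the etherification are intramolecular and run in ordinary glassware. Alternative 2 is a direct replacement for steps 5 and 6 if needed.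

Alternative 3: The cut is at C3–C4 and O1–C8a. In the forward step, the lithium enolate of the ring B ketone A8, which carries the C3 oxygen as an acetal, would be C-acylated by the ring A 2-fluorobenzoyl chloride A9, which carries the C8 side chain. The diketone enolate oxygen would then displace the ortho fluoride to give A7.
- In its favour: the C3 oxygen and the C8 side chain arrive with the fragments, so after ring closure only protecting groups remain. On positional certainty at C3 and C8, and in the number of operations after the union, it is better than the chosen plan.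
- Against it here: A9 is a pentasubstituted fluoroarene. Its 1,1-dimethylallyl group would itself have to be placed regioselectively, so the C8/C6 problem returns earlier on a less forgiving ring. The fluoride to be displaced is flanked by a quaternary carbon and sits on a ring with two donor oxygens, activated by a single acyl group that is partly switched off in the enolate. O-acylation competes with C-acylation. The O5 methyl ether would have to be cleaved at the end under chelation-assisted Lewis acid conditions that threaten the alkenes.
- Comparison: convergence is equal, since both plans join two fragments of similar size in the ring C-forming step. Mechanistically the aryne route relies on strongly driven additions, the alternative on a weakly activated substitution. In step economy the alternative is shorter after the union but longer before it, and the chosen plan ends without any hard ether cleavage.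

Key step: step 12

Assumption: the target has no stereocentre and is made as the single achiral compound; tert-butyl 2-methylbut-3-en-2-yl carbonate, tributyl(3-methylbut-2-en-1-yl)stannane and N-phenylbis(trifluoromethanesulfonimide) are taken as purchasable reagents.

## Steps

Step 1
Reactants: 1 phloroglucinol
Product: 2 3,5-bis(methoxymethoxy)phenol
Conditions: MeOCH2Cl (2.1 equiv), i-Pr2NEt, DMF, 0 °C to rt
Reagents that add atoms: chloromethyl methyl ether, COCCl
Why: Williamson-type O-alkylation of the phenoxide by the reactive α-chloro ether. With two equivalents the bis-ether should be the main component of a statistical mixture, separable by chromatography from the mono- and tris-ethers.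

Step 2
Reactants: 2 3,5-bis(methoxymethoxy)phenol
Product: 3 3,5-bis(methoxymethoxy)phenyl N-isopropylcarbamate
Conditions: i-PrNCO, Et3N (cat.), CH2Cl2, rt
Reagents that add atoms: isopropyl isocyanate, CC(C)N=C=O
Why: Base-catalysed addition of the single free phenol to the isocyanate (carbamoylation). It installs a strong ortho-directing group that can later be removed under mild conditions.

Step 3
Reactants: 3 3,5-bis(methoxymethoxy)phenyl N-isopropylcarbamate
Product: 7 3,5-bis(methoxymethoxy)-2-(trimethylsilyl)phenyl N-isopropylcarbamate, via N-silyl carbamate 4 (not isolated), via ortho-lithiated N-silyl carbamate 5 (not isolated), via N-silyl 2-trimethylsilyl carbamate 6 (not isolated)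
Conditions: t-BuMe2SiOTf (1.1 equiv), TMEDA, Et2O, 0 °C to rt; n-BuLi, TMEDA, −78 °C; Me3SiCl, −78 °C to rt; cold aq. NaHSO4 work-up
Reagents that add atoms: chlorotrimethylsilane, C[Si](C)(C)Cl
Why: In situ N-silylation masks the N–H, which would otherwise be deprotonated and expel the phenoxide; one equivalent of silyl triflate is consumed by nitrogen before it can attack the acetals. Directed ortho-metalation should then occur at the carbon between the carbamate (the stronger director) and an acetal oxygen, not between the two acetal oxygens; the aryllithium is C-silylated and the N–Si bond is hydrolysed on work-up. Any 4-silyl isomer would be inert in step 12 because its silicon would be para to the sulfonate.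

Step 4
Reactants: 7 3,5-bis(methoxymethoxy)-2-(trimethylsilyl)phenyl N-isopropylcarbamate
Product: 9 3,5-bis(methoxymethoxy)-2-(trimethylsilyl)phenyl trifluoromethanesulfonate, via 2-silylphenol 8 (not isolated)
Conditions: DBU, Et2NH, MeCN, 40 °C; then PhNTf2, rt
Reagents that add atoms: N-phenylbis(trifluoromethanesulfonimide), O=S(=O)(N(c1ccccc1)S(=O)(=O)C(F)(F)F)C(F)(F)F
Why: The secondary carbamate is cleaved by E1cB loss of the isocyanate, which diethylamine traps as a urea, and the phenoxide is sulfonylated in the same flask. The medium stays basic, so the acetals and the aryl–silicon bond should survive.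

Step 5
Reactants: 10 6-bromovanillin (2-bromo-4-hydroxy-5-methoxybenzaldehyde)
Product: 11 2-bromo-5-methoxy-4-[(2-methylbut-3-en-2-yl)oxy]benzaldehyde
Conditions: tert-butyl 2-methylbut-3-en-2-yl carbonate (1.5 equiv), Pd(PPh3)4 (cat.), THF, 0 °C
Reagents that add atoms: tert-butyl 2-methylbut-3-en-2-yl carbonate, C=CC(C)(C)OC(=O)OC(C)(C)C
Why: Tsuji–Trost O-allylation: zerovalent palladium ionises the tertiary carbonate with loss of CO2, the tert-butoxide formed deprotonates the phenol, and the phenoxide attacks the dimethyl-substituted allyl terminus at low temperature to give the branched ether. The aryl bromide should not undergo oxidative addition at 0 °C.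

Step 6
Reactants: 11 2-bromo-5-methoxy-4-[(2-methylbut-3-en-2-yl)oxy]benzaldehyde
Product: 13 5-bromo-8-methoxy-2,2-dimethylchroman-6-carbaldehyde, via ortho-prenylphenol 12 (not isolated)
Conditions: xylenes, 135 °C; then p-TsOH·H2O (cat.), 90 °C
Reagents that add atoms: none
Why: Aromatic Claisen rearrangement of the tertiary allyl aryl ether can only deliver to the one free ortho carbon (the other carries OMe), giving the ortho-prenylphenol. The acid then protonates the trisubstituted alkene and the phenol oxygen traps the tertiary cation (Markovnikov hydroalkoxylation) to close the 2,2-dimethylchroman.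

Step 7
Reactants: 13 5-bromo-8-methoxy-2,2-dimethylchroman-6-carbaldehyde
Product: 14 8-methoxy-2,2-dimethyl-5-(3-methylbut-2-en-1-yl)chroman-6-carbaldehyde
Conditions: Bu3SnCH2CH=CMe2 (1.5 equiv), Pd(PPh3)4 (cat.), DMF, 100 °C
Reagents that add atoms: tributyl(3-methylbut-2-en-1-yl)stannane, CCCC[Sn](CCCC)(CCCC)CC=C(C)C
Why: Stille coupling; oxidative addition of zerovalent palladium is helped by the ortho formyl group, and reductive elimination from the allylpalladium intermediate at its less hindered terminus should give the linear prenyl arene. The aldehyde and the aryl ethers are inert under these neutral conditions.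

Step 8
Reactants: 14 8-methoxy-2,2-dimethyl-5-(3-methylbut-2-en-1-yl)chroman-6-carbaldehyde
Product: 15 8-hydroxy-2,2-dimethyl-5-(3-methylbut-2-en-1-yl)chroman-6-carbaldehyde
Conditions: NaSEt (3 equiv), DMF, 130 °C; then cold 1 M HCl
Reagents that add atoms: none
Why: SN2 demethylation by thiolate at the methyl carbon. The chroman ether has no carbon open to SN2 attack, the aldehyde adds thiolate only reversibly, and no aryl halide is left for nucleophilic aromatic substitution.

Step 9
Reactants: 15 8-hydroxy-2,2-dimethyl-5-(3-methylbut-2-en-1-yl)chroman-6-carbaldehyde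
Product: 16 8-(methoxymethoxy)-2,2-dimethyl-5-(3-methylbut-2-en-1-yl)chroman-6-carbaldehyde
Conditions: MeOCH2Cl, i-Pr2NEt, CH2Cl2, 0 °C to rt
Reagents that add atoms: chloromethyl methyl ether, COCCl
Why: O-alkylation of the single phenol to the acetal ether, so that ring B can later be unmasked in the same mild acid step as ring A.

Step 10
Reactants: 16 8-(methoxymethoxy)-2,2-dimethyl-5-(3-methylbut-2-en-1-yl)chroman-6-carbaldehyde
Product: 17 6-(2,2-dibromovinyl)-8-(methoxymethoxy)-2,2-dimethyl-5-(3-methylbut-2-en-1-yl)chroman
Conditions: CBr4, PPh3, Et3N, CH2Cl2, 0 °C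
Reagents that add atoms: carbon tetrabromide, BrC(Br)(Br)Br
Why: First stage of the Corey–Fuchs homologation, a Wittig-type dibromo-olefination of the aldehyde. The amine buffers any HBr, so the acetal and the prenyl alkene should be untouched.

Step 11
Reactants: 17 6-(2,2-dibromovinyl)-8-(methoxymethoxy)-2,2-dimethyl-5-(3-methylbut-2-en-1-yl)chroman
Product: 19 3-[8-(methoxymethoxy)-2,2-dimethyl-5-(3-methylbut-2-en-1-yl)chroman-6-yl]propiolic acid, via lithium acetylide 18 (not isolated)
Conditions: n-BuLi (2.2 equiv), THF, −78 to 0 °C; CO2 (g), −78 °C to rt; cold 0.5 M HCl work-up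
Reagents that add atoms: carbon dioxide, O=C=O
Why: Second stage of the Corey–Fuchs sequence: bromine–lithium exchange, Fritsch–Buttenberg–Wiechell rearrangement and deprotonation give the lithium acetylide, which is carboxylated by CO2. The brief cold acid work-up should leave the acetal in place.

Step 12
Reactants: 19 3-[8-(methoxymethoxy)-2,2-dimethyl-5-(3-methylbut-2-en-1-yl)chroman-6-yl]propiolic acid; 9 3,5-bis(methoxymethoxy)-2-(trimethylsilyl)phenyl trifluoromethanesulfonate (1.5 equiv)
Product: 22 5,7-bis(methoxymethoxy)-2-[8-(methoxymethoxy)-2,2-dimethyl-5-(3-methylbut-2-en-1-yl)chroman-6-yl]-4H-chromen-4-one, via aryne 20 (not isolated), via ortho-hydroxyaryl ynone 21 (not isolated)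
Conditions: CsF (4 equiv), THF, 125 °C, sealed tube
Reagents that add atoms: none
Why: Fluoride removes the trimethylsilyl group of 9 and triflate leaves, releasing the aryne 20 slowly into a solution of the cesium carboxylate of 19. The carboxylate oxygen should add to the aryne carbon meta to the flanking acetal oxygen (the future C8a), because this puts the aryl anion ortho to the inductively withdrawing oxygen and follows the distortion of a 3-alkoxyaryne. The anion then attacks the neighbouring ester carbonyl through a four-membered tetrahedral intermediate, which opens to transfer the acyl group to C4a; this is a net insertion of the aryne into the acyl C–O bond and gives the ortho-acyl phenoxide 21. The closest known reaction type is the insertion of arynes into the C–O bond of carboxylic acids to give ortho-hydroxyaryl ketones, with arylpropiolic acids going on to flavones. Ring C should close by 6-endo-dig oxa-Michael addition of the phenoxide to the ynone β-carbon; this mode is preferred over 5-exo-dig because it gives the conjugated 4-pyranone and the hot basic medium allows the more stable product to form. No stereocentre is created. The step needs three selectivities: orientation of the aryne addition, secured by the oxygen next to the aryne bond; acyl transfer ahead of protonation, secured by the aprotic medium at high temperature with the acid present as its cesium salt; and carboxylate addition ahead of an ene reaction of the prenyl alkene, secured by the much higher nucleophilicity of the carboxylate.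

Step 13
Reactants: 22 5,7-bis(methoxymethoxy)-2-[8-(methoxymethoxy)-2,2-dimethyl-5-(3-methylbut-2-en-1-yl)chroman-6-yl]-4H-chromen-4-one
Product: 25 3-hydroxy-5,7-bis(methoxymethoxy)-2-[8-(methoxymethoxy)-2,2-dimethyl-5-(3-methylbut-2-en-1-yl)chroman-6-yl]-4H-chromen-4-one, via 3-lithioflavone 23 (not isolated), via 3-boronate 24 (not isolated)
Conditions: LiN(i-Pr)2, THF, −78 °C; B(OMe)3; then AcOH, 30% aq. H2O2, 0 °C to rt
Reagents that add atoms: hydrogen peroxide, OO
Why: C3–H is the most acidic C–H of a flavone (vinylic, next to the carbonyl, lithium held by the C4 oxygen), so kinetic deprotonation at −78 °C followed by borylation and oxidative carbon-to-oxygen migration should give the flavonol. Hydrogen peroxide in cold acetic acid should not epoxidise the isolated prenyl alkene in the time needed.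

Step 14
Reactants: 25 3-hydroxy-5,7-bis(methoxymethoxy)-2-[8-(methoxymethoxy)-2,2-dimethyl-5-(3-methylbut-2-en-1-yl)chroman-6-yl]-4H-chromen-4-one
Product: 26 3,5,7-trihydroxy-2-[8-hydroxy-2,2-dimethyl-5-(3-methylbut-2-en-1-yl)chroman-6-yl]-4H-chromen-4-one
Conditions: 3 M aq. HCl, MeOH, 45 °C
Reagents that add atoms: none
Why: Acid-catalysed methanolysis of the three aryl acetals. No hydroxyl sits ortho to the prenyl group, so acid-promoted cyclisation onto the alkene is not available, and dilute acid at this temperature should not hydrate it.

Step 15
Reactants: 26 3,5,7-trihydroxy-2-[8-hydroxy-2,2-dimethyl-5-(3-methylbut-2-en-1-yl)chroman-6-yl]-4H-chromen-4-one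
Product: 27 3,5-dihydroxy-2-[8-hydroxy-2,2-dimethyl-5-(3-methylbut-2-en-1-yl)chroman-6-yl]-7-[(3-methylbut-2-en-1-yl)oxy]-4H-chromen-4-one
Conditions: Me2C=CHCH2Br (1.05 equiv), K2CO3 (1.05 equiv), acetone, rt, Ar
Reagents that add atoms: 1-bromo-3-methylbut-2-ene, CC(C)=CCBr
Why: Williamson O-alkylation of the most acidic hydroxyl: the 7-OH is para to the pyranone carbonyl, the 5-OH is locked in a hydrogen bond to C4=O, and the 3-OH and ring B hydroxyl are weaker acids. With one equivalent of mild base the 7-phenoxide should be the reacting anion.

Step 16
Reactants: 27 3,5-dihydroxy-2-[8-hydroxy-2,2-dimethyl-5-(3-methylbut-2-en-1-yl)chroman-6-yl]-7-[(3-methylbut-2-en-1-yl)oxy]-4H-chromen-4-one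
Product: 28 Broussoflavonol E, 3,5,7-trihydroxy-2-[8-hydroxy-2,2-dimethyl-5-(3-methylbut-2-en-1-yl)chroman-6-yl]-8-(2-methylbut-3-en-2-yl)-4H-chromen-4-one
Conditions: PhNEt2 (degassed), 185 °C, sealed tube, Ar
Reagents that add atoms: none
Why: Aromatic Claisen rearrangement: the O–CH2 bond breaks as the dimethyl-substituted allyl terminus bonds to C8, and tautomerisation restores the phenol with the 1,1-dimethylallyl group in place. C8 should be preferred over C6 because bond fixation by the pyranone ring gives the C7–C8 bond more double-bond character. The basic amine solvent suppresses acid-catalysed cyclisation of the product onto its 7-OH; no stereocentre is formed.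

## Compound list

1 | phloroglucinol | Oc1cc(O)cc(O)c1 | starting material
2 | 3,5-bis(methoxymethoxy)phenol | COCOc1cc(O)cc(OCOC)c1 | intermediate
3 | 3,5-bis(methoxymethoxy)phenyl N-isopropylcarbamate | COCOc1cc(OCOC)cc(OC(=O)NC(C)C)c1 | intermediate
4 | 3,5-bis(methoxymethoxy)phenyl N-(tert-butyldimethylsilyl)-N-isopropylcarbamate (formed in the flask) | COCOc1cc(OCOC)cc(OC(=O)N(C(C)C)[Si](C)(C)C(C)(C)C)c1 | intermediate
5 | 2-lithio-3,5-bis(methoxymethoxy)phenyl N-(tert-butyldimethylsilyl)-N-isopropylcarbamate (formed in the flask) | COCOc1cc(OCOC)c([Li])c(OC(=O)N(C(C)C)[Si](C)(C)C(C)(C)C)c1 | intermediate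
6 | 3,5-bis(methoxymethoxy)-2-(trimethylsilyl)phenyl N-(tert-butyldimethylsilyl)-N-isopropylcarbamate (formed in the flask) | COCOc1cc(OCOC)c([Si](C)(C)C)c(OC(=O)N(C(C)C)[Si](C)(C)C(C)(C)C)c1 | intermediate
7 | 3,5-bis(methoxymethoxy)-2-(trimethylsilyl)phenyl N-isopropylcarbamate | COCOc1cc(OCOC)c([Si](C)(C)C)c(OC(=O)NC(C)C)c1 | intermediate
8 | 3,5-bis(methoxymethoxy)-2-(trimethylsilyl)phenol (formed in the flask) | COCOc1cc(OCOC)c([Si](C)(C)C)c(O)c1 | intermediate
9 | 3,5-bis(methoxymethoxy)-2-(trimethylsilyl)phenyl trifluoromethanesulfonate | COCOc1cc(OCOC)c([Si](C)(C)C)c(OS(=O)(=O)C(F)(F)F)c1 | intermediate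
10 | 6-bromovanillin (2-bromo-4-hydroxy-5-methoxybenzaldehyde) | O=Cc1cc(OC)c(O)cc1Br | starting material
11 | 2-bromo-5-methoxy-4-[(2-methylbut-3-en-2-yl)oxy]benzaldehyde | O=Cc1cc(OC)c(OC(C)(C)C=C)cc1Br | intermediate
12 | 2-bromo-4-hydroxy-5-methoxy-3-(3-methylbut-2-en-1-yl)benzaldehyde (formed in the flask) | O=Cc1cc(OC)c(O)c(CC=C(C)C)c1Br | intermediate
13 | 5-bromo-8-methoxy-2,2-dimethylchroman-6-carbaldehyde | O=Cc1cc(OC)c2c(c1Br)CCC(C)(C)O2 | intermediate
14 | 8-methoxy-2,2-dimethyl-5-(3-methylbut-2-en-1-yl)chroman-6-carbaldehyde | O=Cc1cc(OC)c2c(c1CC=C(C)C)CCC(C)(C)O2 | intermediate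
15 | 8-hydroxy-2,2-dimethyl-5-(3-methylbut-2-en-1-yl)chroman-6-carbaldehyde | O=Cc1cc(O)c2c(c1CC=C(C)C)CCC(C)(C)O2 | intermediate
16 | 8-(methoxymethoxy)-2,2-dimethyl-5-(3-methylbut-2-en-1-yl)chroman-6-carbaldehyde | O=Cc1cc(OCOC)c2c(c1CC=C(C)C)CCC(C)(C)O2 | intermediate
17 | 6-(2,2-dibromovinyl)-8-(methoxymethoxy)-2,2-dimethyl-5-(3-methylbut-2-en-1-yl)chroman | BrC(Br)=Cc1cc(OCOC)c2c(c1CC=C(C)C)CCC(C)(C)O2 | intermediate
18 | {[8-(methoxymethoxy)-2,2-dimethyl-5-(3-methylbut-2-en-1-yl)chroman-6-yl]ethynyl}lithium (formed in the flask) | [Li]C#Cc1cc(OCOC)c2c(c1CC=C(C)C)CCC(C)(C)O2 | intermediate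
19 | 3-[8-(methoxymethoxy)-2,2-dimethyl-5-(3-methylbut-2-en-1-yl)chroman-6-yl]propiolic acid | OC(=O)C#Cc1cc(OCOC)c2c(c1CC=C(C)C)CCC(C)(C)O2 | intermediate
20 | 3,5-bis(methoxymethoxy)benzyne (formed in the flask) | COCOC1=CC(OCOC)=CC#C1 | intermediate
21 | 1-[2-hydroxy-4,6-bis(methoxymethoxy)phenyl]-3-[8-(methoxymethoxy)-2,2-dimethyl-5-(3-methylbut-2-en-1-yl)chroman-6-yl]prop-2-yn-1-one (formed in the flask) | COCOc1cc(O)c(C(=O)C#Cc2cc(OCOC)c3c(c2CC=C(C)C)CCC(C)(C)O3)c(OCOC)c1 | intermediate
22 | 5,7-bis(methoxymethoxy)-2-[8-(methoxymethoxy)-2,2-dimethyl-5-(3-methylbut-2-en-1-yl)chroman-6-yl]-4H-chromen-4-one | COCOc1cc(OCOC)c2c(=O)cc(-c3cc(OCOC)c4c(c3CC=C(C)C)CCC(C)(C)O4)oc2c1 | intermediate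
23 | 3-lithio derivative of 22 (formed in the flask) | COCOc1cc(OCOC)c2c(=O)c([Li])c(-c3cc(OCOC)c4c(c3CC=C(C)C)CCC(C)(C)O4)oc2c1 | intermediate
24 | dimethyl {5,7-bis(methoxymethoxy)-2-[8-(methoxymethoxy)-2,2-dimethyl-5-(3-methylbut-2-en-1-yl)chroman-6-yl]-4-oxo-4H-chromen-3-yl}boronate (formed in the flask) | COCOc1cc(OCOC)c2c(=O)c(B(OC)OC)c(-c3cc(OCOC)c4c(c3CC=C(C)C)CCC(C)(C)O4)oc2c1 | intermediate
25 | 3-hydroxy-5,7-bis(methoxymethoxy)-2-[8-(methoxymethoxy)-2,2-dimethyl-5-(3-methylbut-2-en-1-yl)chroman-6-yl]-4H-chromen-4-one | COCOc1cc(OCOC)c2c(=O)c(O)c(-c3cc(OCOC)c4c(c3CC=C(C)C)CCC(C)(C)O4)oc2c1 | intermediate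
26 | 3,5,7-trihydroxy-2-[8-hydroxy-2,2-dimethyl-5-(3-methylbut-2-en-1-yl)chroman-6-yl]-4H-chromen-4-one | Oc1cc(O)c2c(=O)c(O)c(-c3cc(O)c4c(c3CC=C(C)C)CCC(C)(C)O4)oc2c1 | intermediate
27 | 3,5-dihydroxy-2-[8-hydroxy-2,2-dimethyl-5-(3-methylbut-2-en-1-yl)chroman-6-yl]-7-[(3-methylbut-2-en-1-yl)oxy]-4H-chromen-4-one | CC(C)=CCOc1cc(O)c2c(=O)c(O)c(-c3cc(O)c4c(c3CC=C(C)C)CCC(C)(C)O4)oc2c1 | intermediate
28 | Broussoflavonol E, 3,5,7-trihydroxy-2-[8-hydroxy-2,2-dimethyl-5-(3-methylbut-2-en-1-yl)chroman-6-yl]-8-(2-methylbut-3-en-2-yl)-4H-chromen-4-one | C=CC(C)(C)c1c(O)cc(O)c2c(=O)c(O)c(-c3cc(O)c4c(c3CC=C(C)C)CCC(C)(C)O4)oc12 | target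

## Step count and least certain steps

Total: 16 steps. Longest linear sequence: 12 steps (steps 5 to 16, from 10); the aryne precursor branch (steps 1 to 4) joins at step 12.

Step 12 (key step). Three processes could divert it:
- protonation of the aryl anion before acyl transfer, which would stop at simple O-arylation of the acid;
- thermal loss of CO2 from the cesium arylpropiolate at 125 °C;
- 5-exo closure of the phenoxide onto the ynone, favoured if the hindered ring B slows attack at the β-carbon.

Fallback, from 17 back to 22: 17 would be converted to the acetylide 18 as in step 11 and added at −78 °C to the lithium phenoxide (pre-formed with LiN(SiMe3)2) of 2-hydroxy-4,6-bis(methoxymethoxy)benzaldehyde F1. F1 would be made from commercial 2,4,6-trihydroxybenzaldehyde with two equivalents of chloromethyl methyl ether, the hydrogen-bonded ortho hydroxyl staying free. The addition would give the racemic propargylic alcohol 1-[2-hydroxy-4,6-bis(methoxymethoxy)phenyl]-3-[8-(methoxymethoxy)-2,2-dimethyl-5-(3-methylbut-2-en-1-yl)chroman-6-yl]prop-2-yn-1-ol F2. Oxidation with MnO2 in CH2Cl2 would give 21, now isolated, and catalytic 4-(dimethylamino)pyridine in DMF would close it in the 6-endo mode to 22.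

Step 16. The shift could go to C6 instead of C8, because the hydrogen-bonded 5-OH favours the opposite bond fixation in ring A. The new ortho-(1,1-dimethylallyl)phenol could also cyclise onto the 7-OH, or the allyl group could be lost by ionisation at the temperature needed.

Fallback, from 27 back to 28: acetylation of 27 (Ac2O, pyridine) would give 3,5-diacetoxy-2-[8-acetoxy-2,2-dimethyl-5-(3-methylbut-2-en-1-yl)chroman-6-yl]-7-[(3-methylbut-2-en-1-yl)oxy]-4H-chromen-4-one F3, in which the C5 oxygen can no longer chelate. Rearrangement in PhNEt2 containing Ac2O and NaOAc would trap the new 7-hydroxyl as it forms, giving the tetraacetate of the target, 3,5,7-triacetoxy-2-[8-acetoxy-2,2-dimethyl-5-(3-methylbut-2-en-1-yl)chroman-6-yl]-8-(2-methylbut-3-en-2-yl)-4H-chromen-4-one F4. Methanolysis with K2CO3 in MeOH at rt would then give 28.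

Step 15. Alkylation could spill over to the 3-hydroxyl or the ring B hydroxyl, or occur twice, since a less acidic but more nucleophilic oxide can compete once some of it is formed.

Fallback, from 26 back to 27: peracetylation would give 3,5,7-triacetoxy-2-[8-acetoxy-2,2-dimethyl-5-(3-methylbut-2-en-1-yl)chroman-6-yl]-4H-chromen-4-one F5. Thiophenol and imidazole in N-methylpyrrolidinone would remove only the ester of the most acidic phenol, giving 3,5-diacetoxy-2-[8-acetoxy-2,2-dimethyl-5-(3-methylbut-2-en-1-yl)chroman-6-yl]-7-hydroxy-4H-chromen-4-one F6. Mitsunobu etherification of its single free hydroxyl with 3-methylbut-2-en-1-ol (PPh3, diisopropyl azodicarboxylate) would give the triacetate F3 already described. K2CO3 in MeOH would return 27, or F3 could go straight into the fallback for step 16.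

Step 7. The allyl group could be transferred through its substituted terminus (branched isomer). Coupling at a bromide with two ortho substituents could also be slow enough for reduction of the C–Br bond to compete.

Fallback, from 13 back to 14: acetalisation (ethylene glycol, p-TsOH, toluene, water removal) would give 2-(5-bromo-8-methoxy-2,2-dimethylchroman-6-yl)-1,3-dioxolane F7. Bromine–lithium exchange (n-BuLi, THF, −78 °C), transmetalation with CuBr·SMe2 and alkylation with 1-bromo-3-methylbut-2-ene (arylcopper reagents attack the primary carbon) would give 2-[8-methoxy-2,2-dimethyl-5-(3-methylbut-2-en-1-yl)chroman-6-yl]-1,3-dioxolane F8. Mild hydrolysis (pyridinium p-toluenesulfonate, acetone–water) would return 14.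

Step 5. The branched ether could be re-ionised by palladium and drift to the linear O-prenyl ether, which the acidic phenol makes easier; that ether would rearrange in step 6 to the wrong side chain.

Fallback, from 10 back to 11: alkylation of 10 with 3-chloro-3-methylbut-1-yne (K2CO3, KI, CuI cat., acetone, 55 °C) would give 2-bromo-5-methoxy-4-[(2-methylbut-3-yn-2-yl)oxy]benzaldehyde F9. Semi-hydrogenation (H2, Pd/CaCO3 poisoned with Pb(OAc)2, quinoline, EtOAc) would give 11 with the tertiary connectivity fixed from the start.

## Further compounds

F1 | step 12 | 2-hydroxy-4,6-bis(methoxymethoxy)benzaldehyde | O=Cc1c(O)cc(OCOC)cc1OCOC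
F2 | step 12 | 1-[2-hydroxy-4,6-bis(methoxymethoxy)phenyl]-3-[8-(methoxymethoxy)-2,2-dimethyl-5-(3-methylbut-2-en-1-yl)chroman-6-yl]prop-2-yn-1-ol (racemic) | OC(C#Cc1cc(OCOC)c2c(c1CC=C(C)C)CCC(C)(C)O2)c1c(O)cc(OCOC)cc1OCOC
F3 | step 16 | 3,5-diacetoxy-2-[8-acetoxy-2,2-dimethyl-5-(3-methylbut-2-en-1-yl)chroman-6-yl]-7-[(3-methylbut-2-en-1-yl)oxy]-4H-chromen-4-one | CC(C)=CCOc1cc(OC(C)=O)c2c(=O)c(OC(C)=O)c(-c3cc(OC(C)=O)c4c(c3CC=C(C)C)CCC(C)(C)O4)oc2c1
F4 | step 16 | 3,5,7-triacetoxy-2-[8-acetoxy-2,2-dimethyl-5-(3-methylbut-2-en-1-yl)chroman-6-yl]-8-(2-methylbut-3-en-2-yl)-4H-chromen-4-one | C=CC(C)(C)c1c(OC(C)=O)cc(OC(C)=O)c2c(=O)c(OC(C)=O)c(-c3cc(OC(C)=O)c4c(c3CC=C(C)C)CCC(C)(C)O4)oc12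
F5 | step 15 | 3,5,7-triacetoxy-2-[8-acetoxy-2,2-dimethyl-5-(3-methylbut-2-en-1-yl)chroman-6-yl]-4H-chromen-4-one | CC(=O)Oc1cc(OC(C)=O)c2c(=O)c(OC(C)=O)c(-c3cc(OC(C)=O)c4c(c3CC=C(C)C)CCC(C)(C)O4)oc2c1
F6 | step 15 | 3,5-diacetoxy-2-[8-acetoxy-2,2-dimethyl-5-(3-methylbut-2-en-1-yl)chroman-6-yl]-7-hydroxy-4H-chromen-4-one | Oc1cc(OC(C)=O)c2c(=O)c(OC(C)=O)c(-c3cc(OC(C)=O)c4c(c3CC=C(C)C)CCC(C)(C)O4)oc2c1
F7 | step 7 | 2-(5-bromo-8-methoxy-2,2-dimethylchroman-6-yl)-1,3-dioxolane | COc1cc(C2OCCO2)c(Br)c2c1OC(C)(C)CC2
F8 | step 7 | 2-[8-methoxy-2,2-dimethyl-5-(3-methylbut-2-en-1-yl)chroman-6-yl]-1,3-dioxolane | COc1cc(C2OCCO2)c(CC=C(C)C)c2c1OC(C)(C)CC2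
F9 | step 5 | 2-bromo-5-methoxy-4-[(2-methylbut-3-yn-2-yl)oxy]benzaldehyde | O=Cc1cc(OC)c(OC(C)(C)C#C)cc1Br
A1 | alternative 1 | 5-ethoxy-2-(2-methylbut-3-en-2-yl)-3-(triisopropylsilyloxy)phenol | CCOc1cc(O)c(C(C)(C)C=C)c(O[Si](C(C)C)(C(C)C)C(C)C)c1
A2 | alternative 1 | 3-ethoxycyclobut-2-en-1-one | CCOC1=CC(=O)C1
A3 | alternative 1 | [(3,3-dimethylpent-4-en-1-yn-1-yl)oxy]triisopropylsilane | C=CC(C)(C)C#CO[Si](C(C)C)(C(C)C)C(C)C
A4 | alternative 2 | 5-bromo-8-methoxy-2,2-dimethylchroman-6-carbaldehyde | O=Cc1cc(OC)c2c(c1Br)CCC(C)(C)O2
A5 | alternative 2 | 2-bromo-4-hydroxy-3-(hydroxymethyl)-5-methoxybenzaldehyde | O=Cc1cc(OC)c(O)c(CO)c1Br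
A6 | alternative 2 | isobutene (2-methylpropene) | CC(C)=C
A7 | alternative 3 | 5-methoxy-3,7-bis(methoxymethoxy)-2-[8-(methoxymethoxy)-2,2-dimethyl-5-(3-methylbut-2-en-1-yl)chroman-6-yl]-8-(2-methylbut-3-en-2-yl)-4H-chromen-4-one | C=CC(C)(C)c1c(OCOC)cc(OC)c2c(=O)c(OCOC)c(-c3cc(OCOC)c4c(c3CC=C(C)C)CCC(C)(C)O4)oc12
A8 | alternative 3 | 2-(methoxymethoxy)-1-[8-(methoxymethoxy)-2,2-dimethyl-5-(3-methylbut-2-en-1-yl)chroman-6-yl]ethan-1-one | COCOCC(=O)c1cc(OCOC)c2c(c1CC=C(C)C)CCC(C)(C)O2
A9 | alternative 3 | 2-fluoro-6-methoxy-4-(methoxymethoxy)-3-(2-methylbut-3-en-2-yl)benzoyl chloride | C=CC(C)(C)c1c(OCOC)cc(OC)c(C(=O)Cl)c1F
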